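## Structural features

Selaginellin F is built on an unsymmetrical 1,2,5,6-tetrasubstituted benzene, ring A. C1 carries the methide carbon C7, C2 carries the 2,4-dihydroxyphenyl ring B through a biaryl bond, C5 a hydroxymethyl group and C6 a (4-hydroxyphenyl)ethynyl group, while C3 and C4 bear hydrogen. C7 is bonded to a 4-hydroxyphenyl ring and, through the exocyclic double bond, to a cyclohexa-2,5-dien-1-one ring. These two rings are constitutionally the same 4-oxygenated phenyl unit, so the fuchsone is the two-electron-oxidised form of a bis(4-hydroxyphenyl)methyl group. The molecule has no stereocentre and no stereogenic double bond, and the biaryl axis has too few ortho substituents to be configurationally stable, so the problem is one of regiochemistry and chemoselectivity only. The fragile parts are the para-quinone methide (electrophilic at C7 towards hydride, alcohols and the 2'-hydroxyl of ring B), the diarylalkyne flanked by C7 and the benzylic alcohol (prone to acid-induced cyclisation), and the electron-rich free phenols. The real difficulty is steric: C7 with its two aryl rings is wedged between ring B on C2 and the alkyne on C6, and four different carbon substituents must be placed on adjacent ring A positions. The key step exploits the identity of the two C7 aryl rings: both C7–aryl bonds can be made from one aldehyde carbon on C1 and two molecules of phenol, while a triflate on C6 and an ester on C5 wait as latent alkyne and hydroxymethyl groups.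

## Logic of the disconnections

18 to 17: no skeletal bond is cut. The exocyclic C7=C bond and the dienone carbonyl are traced back to a C7–H bond and a phenolic O–H, the leuco level. The reason is that the quinone methide would not survive hydride, acid or palladium chemistry. The gain is that every earlier step works on a robust triarylmethane. The demand is a mild two-electron oxidation that touches neither ring B, the benzylic alcohol nor the alkyne.

17 to 16: the hydroxymethyl group on C5 is traced back to a methyl ester and the three phenols of ring B and of the alkyne arm to pivalates. One hydride operation then unmasks everything at once. The demand is that the alkyne is not hydrometalated.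

16 to 11 and 15: the C6–C(sp) bond is cut. The alkyne has to arrive after the acid step, because an alkyne ortho to a protonated aldehyde or to a benzylic cation would cyclise. The gain is convergence on two fragments of similar size. The demand is a cross-coupling at an aryl triflate flanked on both sides.

11 to 8 and two molecules of 9: both C7–aryl bonds are cut, which is the strategic simplification. It removes two aryl rings in one operation and reduces C7 to a formyl carbon. The demand is para-selective attack by 9, twice, at a crowded carbon, in an acid that spares the triflate, the ester and the pivalates. The atoms of 8 and 11 map directly onto the target (formyl carbon to C7, triflate carbon to C6, ester carbon to the hydroxymethyl carbon), so their skeletons are kept unchanged and only reagents are refined.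

8 to 7, and 7 to 3 and 6: first the O–S bond of the C6 triflate is cut, then the biaryl bond C2–C1'. Making the C6 triflate only after the biaryl coupling means that a single triflate is present when palladium is used. The demand is a coupling that tolerates a free, chelated phenol and does not hydrolyse pivalates.

3 to 2 to 1: the O–S bond of the C4 triflate and then the ring–formyl bond are cut. This reaches a cheap benzoate that already holds the ester and both oxygens in the right places. The demands are formylation between the two hydroxyls and discrimination of the less hindered hydroxyl.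

6 to 5 to 4: the C–B bond and the two acyl–oxygen bonds are cut. Ring B comes from a bromoresorcinol whose bromine marks the future biaryl carbon. The pivalates have to survive borylation and coupling.

15 to 14 to 13 to 12: the C–H bond of the terminal alkyne is traced to a C–Si bond, then the aryl–alkyne bond and the acyl–oxygen bond are cut. The alkyne arm comes from an iodophenol in three routine operations, and the only demand is a desilylation that leaves the aryl ester intact.

## Other disconnections considered

Alternative 1: The cut goes through the C6–alkyne bond and the C1–C7 bond together. In the forward direction i-PrMgCl would exchange the iodine of the 2-iodoaryl 4-chlorobenzenesulfonate A1, and loss of the sulfonate would give the C1–C6 aryne with the PMB ether on C2. The alkynylmagnesium chloride A2 would add at C6, and the new C1 arylmagnesium would be trapped by the diaryl ketone A3 to give the triaryl carbinol A4.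
- In its favour: two bonds at the two most congested positions are made in one flask without a transition metal. The regiochemistry follows the dependable rule for 3-alkoxy arynes. C7 arrives at the carbinol level, so the fuchsone would come from a dehydration and no polyphenol has to be oxidised.
- Against it here: the arylmagnesium sits between the PMB ether and the new alkyne and must add to a ketone deactivated by two para oxygens, so protonation may outrun addition. A2 must not meet A3 before the aryne is consumed, and i-PrMgCl competes for the aryne. Ring B is still absent in A4 and would need PMB removal, triflation and a Suzuki coupling with a boronate such as 6 next to the tertiary carbinol. The final acid treatment to remove the MOM ethers would generate the trityl cation beside the alkyne and beside the free 2'-hydroxyl of ring B, which invites ring closure.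
- Comparison: on structure, the chosen plan has ring B in place before C7 is elaborated, whereas here the biaryl bond is made at the most hindered moment. On mechanism, the alternative is the equal of the chosen plan in bonds formed per operation and the better in avoiding a palladium coupling at the flanked C6 position. The chosen condensation is the better in using a small aldehyde electrophile and flat nucleophiles. On step economy the two are about equal. The chosen plan is preferred because its end game is hydride and a neutral oxidation, not acid.

Alternative 2: Ring A itself is cut into three alkynes, at C1–C2, C3–C4 and C5–C6. In the forward direction RhCl(PPh3)3 would cyclotrimerise the triyne diester A5. Its butynedioate carbons become C1 and C6, its propargyl alkyne C5 and C4, and its arylethyne C2 and C3. The product is the tetracyclic bis-lactone A6, in which ring A, the phthalide and the benzo[c]chromenone are closed together.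
- In its favour: the tethers fix the position of every substituent, so no formylation or triflation selectivity arises. The biaryl bond is made without cross-coupling. The step is fully atom-economic, and opening the aryl lactone would release the 2'-hydroxyl of ring B with C7 as a carbonyl ready for two aryl nucleophiles.
- Against it here: the target contains neither lactone. Two carbonyls of similar reactivity would have to be told apart: the one on C1 must take two aryl groups, and the one on C6 must be reduced to the aldehyde level, homologated to a terminal alkyne and coupled with an aryl iodide such as 13. A5 is a mixed diester of acetylenedicarboxylic acid with an aryl ester, a strong Michael acceptor that is awkward to assemble. Ester tethers prefer the extended geometry, which disfavours metallacycle closure and calls for high dilution.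
- Comparison: on structure, the alternative is the better in regiocontrol of ring A. The chosen plan is the better in matching functional groups to the target, since aldehyde, triflate and ester each become a target substituent with nothing to undo. On mechanism, the cyclotrimerisation forms three C–C bonds and three rings against two C–C bonds and no ring, but two of those rings must be destroyed. On step economy, the alternative is equal or better up to its key step and clearly longer after it.

Alternative 3: Ring A is cut at C5–C6 and C1–C2 into a 1,3-diyne (C2 to C5) and a propiolate alkyne (C6 and C1). In the forward direction, heating the triyne ester A7 in cyclooctane would bring about a hexadehydro-Diels–Alder cycloaddition. The aryne across C3–C4 would take two hydrogens from the solvent, giving phthalide A8 with ring B on C2 and the methoxy-diarylmethyl group on C1.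
- In its favour: the step needs no reagent. C7 enters with both aryl rings attached and at the carbinol level, so neither a bis-arylation at a crowded centre nor a final oxidation is needed. Ring B is already attached with the same pivalate protection as in the chosen plan, and the tether fixes the regiochemistry.
- Against it here: the alkyne partner carries a fully substituted trityl-type carbon, and the C1–C2 bond must form between two carbons with very large groups. The aryne carbon C3 lies next to ring B, whose 2'-pivaloyloxy oxygen could capture it intramolecularly faster than the bimolecular double hydrogen transfer. The tertiary propargylic ether may ionise at the temperature required. The phthalide carbonyl on C6 must again be turned into the alkyne by reduction, one-carbon homologation and coupling with an iodide such as 13, and the hydride would remove the pivalates early. A final acid step is needed to remove the MOM groups and expel methanol.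
- Comparison: on structure, the alternative is the equal of the chosen plan for ring B and the better for C7, and the worse for C6, which arrives at the wrong oxidation level and one carbon short. On mechanism, a neutral thermal pericyclic step is the better for acid-sensitive groups, while the chosen acid condensation has no intramolecular trap to fear. On step economy, A7 needs a diyne cross-coupling and a separately made propiolic acid, and about four steps follow A8, so the total should equal or exceed that of the chosen route.

Key step: step 7

Remark: the target is taken as the open para-quinone methide; it and every isolated compound of the route are achiral, so no structure needs a stereodescriptor (10 is a racemic transient).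

## Route

Step 1
Reactants: 1 methyl 2,4-dihydroxybenzoate
Product: 2 methyl 3-formyl-2,4-dihydroxybenzoate
Conditions: (CH2)6N4, CF3CO2H, 75 °C; then H2O, 60 °C
Reagents that add atoms: hexamethylenetetramine C1N2CN3CN1CN(C2)C3; water O
Why: Duff formylation; as with other 4-acylresorcinols, the hydrogen bond between the 2-hydroxyl and the ester should direct the iminium electrophile to C3 between the two hydroxyls, and hydrolysis of the benzylic iminium gives the aldehyde. The 5-formyl isomer is the expected minor product and should be separable, since 2 is doubly chelated and less polar.

Step 2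
Reactants: 2 methyl 3-formyl-2,4-dihydroxybenzoate
Product: 3 methyl 3-formyl-2-hydroxy-4-(trifluoromethanesulfonyloxy)benzoate
Conditions: PhNTf2 (1.05 equiv), Et3N, CH2Cl2, 0 °C → rt
Reagents that add atoms: N-phenylbis(trifluoromethanesulfonimide) O=S(=O)(N(c1ccccc1)S(=O)(=O)C(F)(F)F)C(F)(F)F
Why: Selective O-sulfonylation (triflation) of the 4-hydroxyl, which has one ortho neighbour, whereas the 2-hydroxyl is buried between formyl and ester groups and held in the salicylate hydrogen bond. The mild triflimide reagent should discriminate better than the anhydride.

Step 3
Reactants: 4 4-bromoresorcinol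
Product: 5 4-bromo-1,3-phenylene bis(2,2-dimethylpropanoate)
Conditions: t-BuCOCl, Et3N, DMAP (cat.), CH2Cl2, 0 °C → rt
Reagents that add atoms: pivaloyl chloride CC(C)(C)C(=O)Cl
Why: DMAP-catalysed O-acylation of both phenols; the pivalates are chosen because they resist the later acid step and are removed by the final hydride.

Step 4
Reactants: 5 4-bromo-1,3-phenylene bis(2,2-dimethylpropanoate)
Product: 6 4-(4,4,5,5-tetramethyl-1,3,2-dioxaborolan-2-yl)-1,3-phenylene bis(2,2-dimethylpropanoate)
Conditions: B2pin2, PdCl2(dppf) (cat.), KOAc, 1,4-dioxane, 85 °C
Reagents that add atoms: bis(pinacolato)diboron CC1(C)OB(OC1(C)C)B1OC(C)(C)C(C)(C)O1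
Why: Miyaura borylation (oxidative addition of the aryl bromide to zerovalent palladium, transmetalation with the acetate-activated diboron, reductive elimination); KOAc is too weak a base to cleave the pivalates or to cause homocoupling.

Step 5
Reactants: 3 methyl 3-formyl-2-hydroxy-4-(trifluoromethanesulfonyloxy)benzoate; 6 4-(4,4,5,5-tetramethyl-1,3,2-dioxaborolan-2-yl)-1,3-phenylene bis(2,2-dimethylpropanoate)
Product: 7 methyl 2-formyl-3-hydroxy-2',4'-bis(pivaloyloxy)biphenyl-4-carboxylate
Conditions: PdCl2(dppf) (cat.), K3PO4 (anhydrous), 1,4-dioxane, 85 °C
Reagents that add atoms: none
Why: Suzuki–Miyaura coupling; the triflate of 3 is activated by the ortho formyl and para ester groups, and anhydrous phosphate in dioxane protects both the pivalates and the triflate from hydrolysis. The chelated hydroxyl is too hindered and delocalised to interfere, and only two ortho substituents flank the new biaryl bond.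

Step 6
Reactants: 7 methyl 2-formyl-3-hydroxy-2',4'-bis(pivaloyloxy)biphenyl-4-carboxylate
Product: 8 methyl 2-formyl-2',4'-bis(pivaloyloxy)-3-(trifluoromethanesulfonyloxy)biphenyl-4-carboxylate
Conditions: Tf2O, pyridine, CH2Cl2, −20 → 0 °C
Reagents that add atoms: trifluoromethanesulfonic anhydride O=S(=O)(OS(=O)(=O)C(F)(F)F)C(F)(F)F
Why: O-triflation of the one remaining phenol, as is routine for salicylate-type phenols; the strong anhydride is used because this hydroxyl is hindered and chelated, and no selectivity question is left.

Step 7
Reactants: 8 methyl 2-formyl-2',4'-bis(pivaloyloxy)-3-(trifluoromethanesulfonyloxy)biphenyl-4-carboxylate; 9 phenol (two molecules react)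
Product: 11 methyl 2-[bis(4-hydroxyphenyl)methyl]-2',4'-bis(pivaloyloxy)-3-(trifluoromethanesulfonyloxy)biphenyl-4-carboxylate, via mono-aryl benzhydrol 10 (not isolated)
Conditions: 9 (10 equiv), CH3SO3H (3 equiv), CH2Cl2, 0 °C → rt
Reagents that add atoms: none
Why: Double Friedel–Crafts hydroxyalkylation (the aldehyde–phenol condensation by which bisphenols and leuco triarylmethane dyes are made). The acid protonates the formyl group of 8, the para carbon of 9 attacks to give benzhydrol 10, and 10 ionises to a carbenium ion stabilised by its 4-hydroxyphenyl group, which a second molecule of 9 captures through its para carbon, so both C7–aryl bonds form in one flask. No ring is closed and no stereocentre remains, because C7 of 11 bears two identical aryl groups and the racemic centre of 10 is lost on ionisation. The step needs para over ortho attack on 9, and the C2 aryl group and C6 triflate that flank the electrophilic carbon should enforce it, while any ortho adduct formed reversibly should be funnelled to the para,para isomer in the equilibrating acid. It needs intermolecular capture to outrun cyclisation of the cation onto ring B, which the pivalates secure: they deactivate ring B, its 6'-carbon is meta to both oxygens, the acylated 2'-oxygen cannot close a benzo[c]chromene, and 9 is in tenfold excess. It needs the spectators to survive, and the triflate, the methyl ester and the hindered aryl pivalates should be inert to an anhydrous, non-nucleophilic sulfonic acid at room temperature, well below Fries rearrangement temperatures. The product is at the leuco oxidation level and carries on C6 and C5 the handles for the alkyne and the hydroxymethyl group.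

Step 8
Reactants: 12 4-iodophenol
Product: 13 4-iodophenyl 2,2-dimethylpropanoate
Conditions: t-BuCOCl, Et3N, DMAP (cat.), CH2Cl2, 0 °C → rt
Reagents that add atoms: pivaloyl chloride CC(C)(C)C(=O)Cl
Why: DMAP-catalysed O-acylation; the pivalate matches the ring B protection so that one reagent removes all of them later.

Step 9
Reactants: 13 4-iodophenyl 2,2-dimethylpropanoate
Product: 14 4-[(trimethylsilyl)ethynyl]phenyl 2,2-dimethylpropanoate
Conditions: Me3SiC≡CH, PdCl2(PPh3)2 (cat.), CuI (cat.), Et3N, THF, rt
Reagents that add atoms: ethynyltrimethylsilane C#C[Si](C)(C)C
Why: Sonogashira coupling of an aryl iodide at room temperature; the aryl pivalate is inert to the amine base.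

Step 10
Reactants: 14 4-[(trimethylsilyl)ethynyl]phenyl 2,2-dimethylpropanoate
Product: 15 4-ethynylphenyl 2,2-dimethylpropanoate
Conditions: n-Bu4NF, AcOH, THF, 0 °C
Reagents that add atoms: none
Why: Fluoride-induced protodesilylation of the alkynylsilane; buffering with acetic acid keeps the medium non-basic so that the aryl ester is not cleaved.

Step 11
Reactants: 11 methyl 2-[bis(4-hydroxyphenyl)methyl]-2',4'-bis(pivaloyloxy)-3-(trifluoromethanesulfonyloxy)biphenyl-4-carboxylate; 15 4-ethynylphenyl 2,2-dimethylpropanoate
Product: 16 methyl 2-[bis(4-hydroxyphenyl)methyl]-2',4'-bis(pivaloyloxy)-3-{[4-(pivaloyloxy)phenyl]ethynyl}biphenyl-4-carboxylate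
Conditions: PdCl2(PPh3)2 (cat.), CuI (cat.), n-Bu4NI, Et3N, DMF, 70 °C, argon
Reagents that add atoms: none
Why: Sonogashira coupling of an aryl triflate; the ortho ester activates the C6–O bond for oxidative addition and the iodide additive is known to help triflate couplings. A tertiary amine is the only base, so the phenols stay largely un-ionised, and any pivaloyl migration between phenols is harmless because the next step removes every acyl group. Exclusion of oxygen prevents alkyne homocoupling and premature oxidation of the leuco unit.

Step 12
Reactants: 16 methyl 2-[bis(4-hydroxyphenyl)methyl]-2',4'-bis(pivaloyloxy)-3-{[4-(pivaloyloxy)phenyl]ethynyl}biphenyl-4-carboxylate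
Product: 17 2-[bis(4-hydroxyphenyl)methyl]-4-(hydroxymethyl)-3-[(4-hydroxyphenyl)ethynyl]biphenyl-2',4'-diol (leuco selaginellin F)
Conditions: i-Bu2AlH (14 equiv), THF, −78 → 0 °C; then aq. potassium sodium tartrate
Reagents that add atoms: none
Why: Hydride reduction with i-Bu2AlH; the methyl ester goes to the primary alcohol and each aryl pivalate is cleaved reductively to the phenoxide and neopentyl alkoxide, so one reagent unmasks every oxygen (two equivalents are consumed by the free phenols). In THF at or below 0 °C a diarylalkyne should not be hydroaluminated.

Step 13
Reactants: 17 2-[bis(4-hydroxyphenyl)methyl]-4-(hydroxymethyl)-3-[(4-hydroxyphenyl)ethynyl]biphenyl-2',4'-diol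
Product: 18 selaginellin F
Conditions: chloranil (1.05 equiv), THF, rt, dark, argon
Reagents that add atoms: none
Why: Dehydrogenation of a leuco 4-hydroxytriarylmethane to a fuchsone; chloranil abstracts hydride from the triply benzylic C7–H, which two para-hydroxyphenyl groups activate, and the resulting 4-hydroxytrityl cation loses its phenolic proton to give the para-quinone methide. Either of the two identical C7 rings may become the dienone, so no isomer arises, and the mild, acid-free quinone should leave ring B, the benzylic alcohol and the alkyne untouched.

## Compound list

1 | methyl 2,4-dihydroxybenzoate | COC(=O)c1ccc(O)cc1O | starting material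
2 | methyl 3-formyl-2,4-dihydroxybenzoate | COC(=O)c1ccc(O)c(C=O)c1O | intermediate
3 | methyl 3-formyl-2-hydroxy-4-(trifluoromethanesulfonyloxy)benzoate | COC(=O)c1ccc(OS(=O)(=O)C(F)(F)F)c(C=O)c1O | intermediate
4 | 4-bromoresorcinol (4-bromobenzene-1,3-diol) | Oc1ccc(Br)c(O)c1 | starting material
5 | 4-bromo-1,3-phenylene bis(2,2-dimethylpropanoate) | CC(C)(C)C(=O)Oc1ccc(Br)c(OC(=O)C(C)(C)C)c1 | intermediate
6 | 4-(4,4,5,5-tetramethyl-1,3,2-dioxaborolan-2-yl)-1,3-phenylene bis(2,2-dimethylpropanoate) | CC(C)(C)C(=O)Oc1ccc(B2OC(C)(C)C(C)(C)O2)c(OC(=O)C(C)(C)C)c1 | intermediate
7 | methyl 2-formyl-3-hydroxy-2',4'-bis(pivaloyloxy)biphenyl-4-carboxylate | COC(=O)c1ccc(-c2ccc(OC(=O)C(C)(C)C)cc2OC(=O)C(C)(C)C)c(C=O)c1O | intermediate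
8 | methyl 2-formyl-2',4'-bis(pivaloyloxy)-3-(trifluoromethanesulfonyloxy)biphenyl-4-carboxylate | COC(=O)c1ccc(-c2ccc(OC(=O)C(C)(C)C)cc2OC(=O)C(C)(C)C)c(C=O)c1OS(=O)(=O)C(F)(F)F | intermediate
9 | phenol | Oc1ccccc1 | starting material
10 | methyl 2-[hydroxy(4-hydroxyphenyl)methyl]-2',4'-bis(pivaloyloxy)-3-(trifluoromethanesulfonyloxy)biphenyl-4-carboxylate (racemic, not isolated) | COC(=O)c1ccc(-c2ccc(OC(=O)C(C)(C)C)cc2OC(=O)C(C)(C)C)c(C(O)c2ccc(O)cc2)c1OS(=O)(=O)C(F)(F)F | intermediate
11 | methyl 2-[bis(4-hydroxyphenyl)methyl]-2',4'-bis(pivaloyloxy)-3-(trifluoromethanesulfonyloxy)biphenyl-4-carboxylate | COC(=O)c1ccc(-c2ccc(OC(=O)C(C)(C)C)cc2OC(=O)C(C)(C)C)c(C(c2ccc(O)cc2)c2ccc(O)cc2)c1OS(=O)(=O)C(F)(F)F | intermediate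
12 | 4-iodophenol | Oc1ccc(I)cc1 | starting material
13 | 4-iodophenyl 2,2-dimethylpropanoate | CC(C)(C)C(=O)Oc1ccc(I)cc1 | intermediate
14 | 4-[(trimethylsilyl)ethynyl]phenyl 2,2-dimethylpropanoate | CC(C)(C)C(=O)Oc1ccc(C#C[Si](C)(C)C)cc1 | intermediate
15 | 4-ethynylphenyl 2,2-dimethylpropanoate | CC(C)(C)C(=O)Oc1ccc(C#C)cc1 | intermediate
16 | methyl 2-[bis(4-hydroxyphenyl)methyl]-2',4'-bis(pivaloyloxy)-3-{[4-(pivaloyloxy)phenyl]ethynyl}biphenyl-4-carboxylate | COC(=O)c1ccc(-c2ccc(OC(=O)C(C)(C)C)cc2OC(=O)C(C)(C)C)c(C(c2ccc(O)cc2)c2ccc(O)cc2)c1C#Cc1ccc(OC(=O)C(C)(C)C)cc1 | intermediate
17 | 2-[bis(4-hydroxyphenyl)methyl]-4-(hydroxymethyl)-3-[(4-hydroxyphenyl)ethynyl]biphenyl-2',4'-diol (leuco selaginellin F) | OCc1ccc(-c2ccc(O)cc2O)c(C(c2ccc(O)cc2)c2ccc(O)cc2)c1C#Cc1ccc(O)cc1 | intermediate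
18 | selaginellin F, 4-{[2',4'-dihydroxy-4-(hydroxymethyl)-3-[(4-hydroxyphenyl)ethynyl]biphenyl-2-yl](4-hydroxyphenyl)methylidene}cyclohexa-2,5-dien-1-one | O=C1C=CC(=C(c2ccc(O)cc2)c2c(-c3ccc(O)cc3O)ccc(CO)c2C#Cc2ccc(O)cc2)C=C1 | target

## Step count and least certain steps

Total: 13 steps. Longest linear sequence: 8 steps (steps 1, 2, 5, 6, 7, 11, 12 and 13, from 1 to 18). The ring B boronate takes two steps (3 and 4) and the alkyne arm three (8 to 10).

Step 7 (key step). The most likely failure is loss of chemoselectivity at the cation stage. The mono-aryl carbenium ion could cyclise onto ring B, the 2'-pivaloyl group could be lost in acid with closure to a benzo[c]chromene, or the crowded aldehyde could react so slowly that forcing conditions start to cleave or migrate the pivalates. The fallback sets out from 8 and separates the two bond formations. A rhodium-catalysed, base-free 1,2-addition of commercial 4-hydroxyphenylboronic acid to the aldehyde (Rh(acac)(CO)2, dppf, DME/H2O, 80 °C) makes the first C7–aryl bond by nucleophilic arylation and gives benzhydrol 10, this time isolated. 10 ionises under far milder acid than the aldehyde needs (catalytic TsOH or BF3·OEt2, CH2Cl2, 0 °C, excess 9), and the route is rejoined at 11. This fallback makes no compound outside the list (entry F0).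

Step 11. Oxidative addition at the C6 triflate, flanked by the ester and the diarylmethyl group, may be slow. Homocoupling of the alkyne, S–O cleavage of the triflate by phenoxide or amine, and acyl migration would then compete. The fallback sets out from 11 and removes both the base and the copper. The two phenols are capped (t-BuCOCl, Et3N, DMAP) to give methyl 2-{bis[4-(pivaloyloxy)phenyl]methyl}-2',4'-bis(pivaloyloxy)-3-(trifluoromethanesulfonyloxy)biphenyl-4-carboxylate F1. Alkyne 15 is converted with Bu3SnOMe (neat, 60 °C) into tributyl{[4-(pivaloyloxy)phenyl]ethynyl}stannane F2. A Stille coupling of F1 with F2 (Pd(PPh3)4, LiCl, 1,4-dioxane, 100 °C) gives the pentapivalate alkyne F3. The i-Bu2AlH treatment of step 12, with a larger excess, removes five pivalates and reduces the ester, and the route is rejoined at 17.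

Step 13. The oxidation may be unselective (attack on ring B or on the benzylic alcohol) or incomplete, since hydride abstraction from the crowded C7–H may be slow. The quinone methide may also add the 2'-hydroxyl or a nucleophilic solvent. The fallback sets out from 17 and changes the mechanism from hydride abstraction to oxidation of the phenol O–H: Ag2O in dry THF/Et2O at room temperature, the classical reagent for converting para-alkylphenols into quinone methides. Only the two C7-bound rings have a para benzylic hydrogen and can collapse to a quinone methide, the oxidant is removed by filtration, and no acid is present. The route is rejoined at 18. This fallback makes no compound outside the list (entry F0).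

Step 1. Formylation at C5, para to the 2-hydroxyl, may compete with attack at C3, and diformylation may occur. The fallback sets out from 1 and blocks C5. Bromination (NBS, MeCN, 0 °C) gives methyl 5-bromo-2,4-dihydroxybenzoate F4, which is also a commercial compound. The same Duff conditions can then reach only C3 and give methyl 5-bromo-3-formyl-2,4-dihydroxybenzoate F5. Palladium-catalysed formate transfer (Pd(OAc)2, PPh3, HCO2H, Et3N, DMF, 80 °C) removes the bromine without reducing the aryl aldehyde, and the route is rejoined at 2.

Step 2. The two chelated hydroxyls may not be discriminated, leading to triflation at the 2-hydroxyl or at both. The fallback sets out from 2 and moves the selection from the oxygen to the palladium step. Exhaustive triflation (Tf2O, pyridine, CH2Cl2, 0 °C) gives methyl 3-formyl-2,4-bis(trifluoromethanesulfonyloxy)benzoate F6. One equivalent of 6 is then coupled (Pd(PPh3)4, K3PO4, 1,4-dioxane, 70 °C) at the C4 triflate, which has one ortho neighbour against two for the C2 triflate; this steric site selection is established for bis-triflates of dihydroxybenzoates. The route is rejoined directly at 8.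

Step 12. Cleavage of the hindered pivalates may be incomplete, and warming to force it may bring on hydroalumination of the alkyne, directed by the neighbouring aluminium alkoxide. The fallback sets out from 16 and separates solvolysis from reduction. K2CO3 in MeOH/THF at room temperature removes the three aryl pivalates to give methyl 2-[bis(4-hydroxyphenyl)methyl]-2',4'-dihydroxy-3-[(4-hydroxyphenyl)ethynyl]biphenyl-4-carboxylate F7. LiBH4 (THF with a little MeOH, 0 → 40 °C), which does not touch alkynes, then reduces the ester, and the route is rejoined at 17.

## Further compounds

F0 | step 7 | none | none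
F1 | step 11 | methyl 2-{bis[4-(pivaloyloxy)phenyl]methyl}-2',4'-bis(pivaloyloxy)-3-(trifluoromethanesulfonyloxy)biphenyl-4-carboxylate | COC(=O)c1ccc(-c2ccc(OC(=O)C(C)(C)C)cc2OC(=O)C(C)(C)C)c(C(c2ccc(OC(=O)C(C)(C)C)cc2)c2ccc(OC(=O)C(C)(C)C)cc2)c1OS(=O)(=O)C(F)(F)F
F2 | step 11 | tributyl{[4-(pivaloyloxy)phenyl]ethynyl}stannane | CCCC[Sn](CCCC)(CCCC)C#Cc1ccc(OC(=O)C(C)(C)C)cc1
F3 | step 11 | methyl 2-{bis[4-(pivaloyloxy)phenyl]methyl}-2',4'-bis(pivaloyloxy)-3-{[4-(pivaloyloxy)phenyl]ethynyl}biphenyl-4-carboxylate | COC(=O)c1ccc(-c2ccc(OC(=O)C(C)(C)C)cc2OC(=O)C(C)(C)C)c(C(c2ccc(OC(=O)C(C)(C)C)cc2)c2ccc(OC(=O)C(C)(C)C)cc2)c1C#Cc1ccc(OC(=O)C(C)(C)C)cc1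
F0 | step 13 | none | none
F4 | step 1 | methyl 5-bromo-2,4-dihydroxybenzoate | COC(=O)c1cc(Br)c(O)cc1O
F5 | step 1 | methyl 5-bromo-3-formyl-2,4-dihydroxybenzoate | COC(=O)c1cc(Br)c(O)c(C=O)c1O
F6 | step 2 | methyl 3-formyl-2,4-bis(trifluoromethanesulfonyloxy)benzoate | COC(=O)c1ccc(OS(=O)(=O)C(F)(F)F)c(C=O)c1OS(=O)(=O)C(F)(F)F
F7 | step 12 | methyl 2-[bis(4-hydroxyphenyl)methyl]-2',4'-dihydroxy-3-[(4-hydroxyphenyl)ethynyl]biphenyl-4-carboxylate | COC(=O)c1ccc(-c2ccc(O)cc2O)c(C(c2ccc(O)cc2)c2ccc(O)cc2)c1C#Cc1ccc(O)cc1
A1 | alternative 1 | 2-iodo-3-[(4-methoxybenzyl)oxy]-6-[(methoxymethoxy)methyl]phenyl 4-chlorobenzenesulfonate | COCOCc1ccc(OCc2ccc(OC)cc2)c(I)c1OS(=O)(=O)c1ccc(Cl)cc1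
A2 | alternative 1 | {[4-(methoxymethoxy)phenyl]ethynyl}magnesium chloride | COCOc1ccc(C#C[Mg]Cl)cc1
A3 | alternative 1 | 4,4'-bis(methoxymethoxy)benzophenone | COCOc1ccc(C(=O)c2ccc(OCOC)cc2)cc1
A4 | alternative 1 | {2-[(4-methoxybenzyl)oxy]-5-[(methoxymethoxy)methyl]-6-{[4-(methoxymethoxy)phenyl]ethynyl}phenyl}bis[4-(methoxymethoxy)phenyl]methanol | COCOCc1ccc(OCc2ccc(OC)cc2)c(C(O)(c2ccc(OCOC)cc2)c2ccc(OCOC)cc2)c1C#Cc1ccc(OCOC)cc1
A5 | alternative 2 | 2-ethynyl-5-(methoxymethoxy)phenyl prop-2-yn-1-yl but-2-ynedioate | C#CCOC(=O)C#CC(=O)Oc1cc(OCOC)ccc1C#C
A6 | alternative 2 | 3-(methoxymethoxy)-6H-benzo[c]chromen-6-one with a γ-lactone fused across C7–C8 (carbonyl on C7, OCH2 on C8) | O=C1OCc2ccc3-c4ccc(OCOC)cc4OC(=O)c3c21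
A7 | alternative 3 | 5-[2,4-bis(pivaloyloxy)phenyl]penta-2,4-diyn-1-yl 4-methoxy-4,4-bis[4-(methoxymethoxy)phenyl]but-2-ynoate | COC(C#CC(=O)OCC#CC#Cc1ccc(OC(=O)C(C)(C)C)cc1OC(=O)C(C)(C)C)(c1ccc(OCOC)cc1)c1ccc(OCOC)cc1
A8 | alternative 3 | 6-[2,4-bis(pivaloyloxy)phenyl]-7-{methoxybis[4-(methoxymethoxy)phenyl]methyl}isobenzofuran-1(3H)-one | O=C1OCc2ccc(-c3ccc(OC(=O)C(C)(C)C)cc3OC(=O)C(C)(C)C)c(C(OC)(c3ccc(OCOC)cc3)c3ccc(OCOC)cc3)c12
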